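| setting | noon | dawn | autumn | flask |
|---|---|---|---|---|
| first end groups | 0.22 M | 0.33 M | 0.44 M | 0.44 M |
| second end groups | 0.462 M | 0.462 M | 0.23 M | 0.462 M |
| remark | run made earlier | run made earlier | run made earlier |  |
| time |  |  |  | 15 d |

- noon (time / d: links / %, rings / %): 2.08: 22.9, 76.4; 4.00: 23.3, 76.5; 6.00: 23.3, 76.8; 8.00: 23.1, 77.5; 10.0: 23.5, 76.8; 12.0: 23.1, 76.2
- dawn (time / d: links / %, rings / %): 0.833: 19.3, 75.5; 2.50: 20.2, 80.1; 4.00: 19.6, 79.6; 6.00: 20.7, 79.7; 10.0: 20.3, 80.2; 12.0: 20.1, 79.2
- autumn (time / d: links / %, rings / %): 2.50: 4.1, 48.2; 5.00: 4.4, 47.5; 8.00: 4.6, 47.6; 10.0: 4.4, 48.2; 12.0: 5.1, 47.8

(scatter of a reading: 0.3 percentage points)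

- the earlier runs were read with a standard deviation of 0.3 percentage points
- the reaction counts as stopped when no species that holds the first end groups changes by six tenths of a point or more over the second half of the time

* at 15 d, what has stopped the reaction, if anything has (all of the first end groups has reacted / the second end groups has run out first / it is still moving)
* how much links there is at 15 d, in percent of the first end groups charged
* how much rings there is at 15 d, in percent of the first end groups charged

Amounts first: in the last reading of the dawn run, links and rings together held 99.3% of the first end groups charged, so I read the first end groups of that run as used up. But in the last reading of the autumn run the sum stood at 52.9%, or 0.233 M, close to the 0.23 M of second end groups charged, so I took the two groups to react one to one. So for this flask, with c(second end groups) 0.462 M above c(first end groups) 0.44 M, I expected first end groups to be the limiting reagent.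

Yet the last readings of links stood at 23.1% in the noon run and 5.1% in the autumn run, so as a trial I took the ratio of links to rings to follow c(second end groups), solved it at the start and end of a run, and joined the two by their mean. This gave my split constant, a selectivity factor: links per ring formed, per molar of second end groups. The dawn readings from 2.50 d on gave 0.852 M⁻¹. In this flask I took c(second end groups) to fall from 0.462 M to 0.0220 M, a mean of 0.242 M, so I reckoned 17.1% links and 82.9% rings.

The forecast expected the same end and differed slightly in the split: all of the first end groups has reacted, 16.5% links and 83.5% rings, noting that “Links fall as more second end groups are consumed”.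

The flask gave: all of the first end groups has reacted, 16.8% links and 83.2% rings.

    first end groups + second end groups → rings, rate k1*[first end groups] as long as [second end groups] is above zero (k = 0.127 h⁻¹)
    first end groups + second end groups → links (k = 0.111 M⁻¹ h⁻¹)

In this flask, rings used first end groups 2.5 times as fast as links at the start, where the split constant gave 2.54, and 5.1 times as fast at 0.199 d. The neighbouring flask, the same flask but with 0.79 M of second end groups, had a mean c(second end groups) of 0.570 M between start and end, for which the split constant gave 32.7% links, and at 15.0 d that flask held 32.9% links.

All runs are simulated with made-up constants, and the scatter is random.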